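All constants belong to no real substance; the result is computed.

The product D.G is built from D, so I first wanted to know how much free D each flask held at the end.

    Q → D (k1 = 7.2 × 10⁻⁵ s⁻¹, Ea1 = 122 kJ mol⁻¹)
    X → G (k2 = 3.7 × 10⁻⁵ s⁻¹, Ea2 = 123 kJ mol⁻¹)
    D + G → D.G (k3 = 3.2 × 10⁻⁴ M⁻¹ s⁻¹, Ea3 = 79.0 kJ mol⁻¹)
    Q + D.G ⇌ Q.D.G, settled at all times (K4 = 82 M⁻¹, ΔH4 = 54.0 kJ mol⁻¹)
    Q + G → Q.G (k5 = 4.5 × 10⁻⁵ M⁻¹ s⁻¹, Ea5 = 99.0 kJ mol⁻¹)
    D → L (k6 = 6.3 × 10⁻⁵ s⁻¹, Ea6 = 107 kJ mol⁻¹)
    (constants at 70 °C)

| setting | alder | cedar | ash |
|---|---|---|---|
| Q | 0.16 M | 0.16 M | 0.16 M |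
| X | 0.192 M | 0.192 M | 0.192 M |
| temperature | 45 °C | 70 °C | 95 °C |
| time | 4.0 h | 4.0 h | 4.0 h |

- percent here means Q units held: one Q.D.G counts as two
- what is said of D.G includes Q.D.G
- constants are those at 70 °C; use the activation energies and enthalpies for any other temperature
- in an amount of D.G, one Q.D.G counts as one D.G

1. the flask that comes out highest in amount of D, in percent of the Q charged, or "all alike" when all lie within 1.5 percentage points (alder / cedar / ash / all alike)
2. D at the end, in percent of the Q charged, alder
3. D at the end, in percent of the Q charged, cedar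
4. D at the end, in percent of the Q charged, ash

I reckoned with one number, the clock of a flask: the base-ten logarithm of the rate constant of Q → D at the flask's temperature times the time, 1.28 for ash. Beside it I set a, that same product before the logarithm, and b, the like product for D → L. The last column is the fraction of the Q charged that stands as D when these two steps run as consecutive first-order reactions: a/(b−a) times (e^−a − e^−b).

| flask | a | b | clock | D reckoned |
|---|---|---|---|---|
| alder | 0.0360 | 0.0476 | −1.44 | 3.45% |
| cedar | 1.04 | 0.907 | 0.0157 | 39.3% |
| ash | 18.9 | 11.6 | 1.28 | 0.00241% |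

In the alder row the clock stood well below zero: in this reckoning hardly any of the Q had turned to D, and with b at 0.0476 the figure for D stayed close to a. In the cedar row the clock stood near zero, and these two steps put the peak of D at 4.12 h, so in this reckoning cedar was read close to its top. That row leaves out D + G → D.G, which uses D as well, so I took its figure as high. In the ash row the clock stood more than one power of ten above zero, far past the peak. Its figure counts no Q held in Q.D.G, so I committed to "small" and not to the figure. My order was cedar above both others.

The forecast also named cedar, with 3.4% for alder, 35% for cedar and 0.25% for ash, the last far above my row, as a level “fed by Q slowly released from Q.D.G”.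

The simulation gave cedar as highest, with D at 3.45% in alder, 33.7% in cedar and 0.174% in ash, the flask at clock 1.28. The same ash flask read at 1.0 h has a clock lower by 0.602, which is 0.675, with a at 4.73 and b at 2.90, and the two steps then give 12.0% of D. At that reading the ash flask held 5.75% of D, half of that figure and far more than its 0.174% at 4.0 h.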